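I began with the readings.

| flask | starting material | coupling partner | remark | time |
|---|---|---|---|---|
| spring | 0.055 M | 0.040 M | run made earlier |  |
| south-west | 0.10 M | 0.0800 M |  | 40 min |
| east | 0.030 M | 0.120 M |  | 40 min |
| north | 0.050 M | 0.0600 M |  | 40 min |
| south-east | 0.050 M | 0.0400 M |  | 40 min |
| south | 0.030 M | 0.150 M |  | 40 min |
| north-west | 0.015 M | 0.0100 M |  | 40 min |

spring run (percent of the starting material charged): time / min: single product / % = 0.667: 7.0; 1.00: 9.7; 2.00: 18.6; 3.00: 23.9; 5.00: 34.9; 8.00: 44.8

(standard deviation of a reading: 1 percentage point)

- amounts and yields of single product count crystals too
- given per volume of solution although it is solid: crystals
- what may be going on: coupling partner + single product -> double product; starting material + coupling partner -> single product; single product <-> isomer of the product; crystals <-> single product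

* the flasks by amount of single product, in percent of the starting material charged, highest first, at 40 min (south-west / east / north / south-east / south / north-west)
* the amount of single product, in percent of the starting material charged of the flask you put first, at 40 min
* the amount of single product, in percent of the starting material charged of the flask you put last, at 40 min

The spring run was the one run I had, so my reckoning had to start there. I read its last point as starting material consumed by one second-order step, which gave 3.02 /M/min for the coupling constant, the rate of the first coupling divided by both concentrations. The reading at 2.00 min gave 2.99 /M/min, so I kept the constant, but these readings gave me no figure for any loss of single product.

I then solved both ends. At the early end, the half-life of starting material in north, with partner as charged, was 3.82 min, shorter than 40 min. At the late end the limiting reagent, partner in south-west, caps the consumed share of that flask at 80.0%, while north has 1.20 equivalents of partner. The second-order law joins the ends: with charges a and b of starting material and partner and E = exp((b − a)kt), the consumed share is b(E − 1)/(bE − a).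

For north this gave 93.4%. That share is consumed starting material, not single product, so I expected north somewhat lower. East and south carry 4.00 and 5.00 equivalents of partner, so I placed them below north on judgement.

The forecast gave north > east > south > south-west > south-east > north-west, with 88% (76% to 97%) for the first and 45% (36% to 49%) for the last, on this ground: “I expect modest over-coupling, which puts north first”.

The flasks gave north > south-west > east > south-east > south > north-west, with 88.7% for the first and 41.8% for the last.

    coupling partner + single product → double product (k = 0.0720 /M/s)
    starting material + coupling partner → single product (k = 0.0550 /M/s)
    single product ⇌ isomer of the product (K = 1.00, k = 0.00880 /s)
    crystals ⇌ single product, rate k4*(cs4 - [single product]) while solid is left; crystals form when [single product] > cs4 (solubility = 0.500 mM, k = 0.890 /s)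

North kept 6.50% of its starting material at 40.0 min, and my constant had left 6.60%. The same flask with 0.036 M of partner kept 33%, against 32.3% reckoned. In north at 4.17 min, the second coupling, partner with single product to double product, gave dissolved single product a half-life of 4.4 min, shorter than 40 min, but gave the partner a half-life of 4.8 h, longer than 40 min. At 40.0 min north held 87.7% as crystals and 3.83% as double product.

(The numbers in the tables come from a simulation for an exercise, and the scatter is random.)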